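**Retrosynthetic overview**
1. Numbering follows cyclohepta[b]furan-2-one (O1, C2, C3, C3a, C4–C8, C8a; side chain C1′–C4′ on C7). Late disconnections: the 3-methylene group comes from a 3-CH2OSi handle (mesylate elimination), the (Z)-but-2-enoyl group from a C7 vinyl group (ozonolysis, (Z)-propenyl addition, oxidation), and the ester from acylation of 8-OH.
2. Key disconnection: C5–C6 and C7–C8 are cut together. This splits the cycloheptane into the C8–C8a–C3a–C4–C5 1,5-dialdehyde 10, with the lactone already in place, and the two-carbon C6–C7 unit. That unit is delivered as the vicinal bis(boronate) 14 of a 2-silyloxy diene (relay double allylboration, formal [5+2]).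
3. Enabling feature: on the seven-membered ring the carbinol carbons C5 and C8 flank C6–C7 in a 1,4-relation, and C7 carries both an oxygen and the carbon branch C1′. C5(OH)–C6–C7=C1′ and then C8(OH)–C7–C1′=C2′ are therefore two overlapping homoallylic-alcohol retrons.
4. Ring order: cyclopentene (temporary carbocycle) → γ-lactone by iodolactonisation → cyclopentene cleaved to 10 → cycloheptane in the key step.
5. Stereochemistry: C3a is set by asymmetric allylic alkylation and C8a follows from it. C6, C7 and C8 are set in the key step. C5 emerges α and is reset by oxidation and 7-OH-directed reduction.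

Key step: step 9

Remark: β is the face of the bicycle that carries H-3a and H-8a, and α is the opposite face. The target is 5β-OH, 6α-CH3, 7α-OH, 7β-acyl, 8β-O-acyl.
Assumption: the antipodes of the DACH-phenyl ligand (step 1) and of TRIP (step 9) are written as the usual models predict. Should the sense be opposite, the other antipode is used.

**Route**

Step 1
Reactants: 1 (±)-cyclopent-2-en-1-yl acetate; 2 dimethyl malonate
Product: 3 dimethyl 2-[(1R)-cyclopent-2-en-1-yl]malonate
Conditions: [Pd(C3H5)Cl]2 (2.5 mol %), (S,S)-DACH-phenyl bis(2-diphenylphosphinobenzamide) ligand (7.5 mol %), Cs2CO3, CH2Cl2, 0 °C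
Reagents that add atoms: none
Why: Tsuji–Trost asymmetric allylic alkylation, in which both enantiomers of 1 ionise to the same meso π-allyl palladium complex and the chiral pocket sends malonate to one terminus, setting the future C3a.

Step 2
Reactants: 3 dimethyl 2-[(1R)-cyclopent-2-en-1-yl]malonate
Product: 5 2-[(1S)-cyclopent-2-en-1-yl]acetic acid, via malonic diacid 4 (not isolated)
Conditions: NaOH, MeOH/H2O, reflux; HCl; then neat, 170 °C
Reagents that add atoms: sodium hydroxide, [Na+].[OH-]
Why: Saponification and thermal decarboxylation (malonic ester synthesis) remove the surplus carboxyl group without touching the non-acidic allylic stereocentre.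

Step 3
Reactants: 5 2-[(1S)-cyclopent-2-en-1-yl]acetic acid
Product: 6 (3aS,6R,6aR)-6-iodohexahydro-2H-cyclopenta[b]furan-2-one (cis-fused, iodine trans to the ring oxygen)
Conditions: I2, KI, NaHCO3, THF/H2O, 0 °C to rt, dark
Reagents that add atoms: iodine, [I][I]
Why: Iodolactonisation, in which 5-exo attack of the tethered carboxylate anti to the iodonium ion gives the cis-fused lactone and sets the future C8a from C3a.

Step 4
Reactants: 6 iodolactone
Product: 7 (3aS,6aR)-3,3a,4,6a-tetrahydro-2H-cyclopenta[b]furan-2-one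
Conditions: DBU, toluene, 80 °C
Reagents that add atoms: none
Why: E2 dehydroiodination; H-6a is cis to iodine, so only a C5 hydrogen is anti-periplanar and the alkene forms next to the C–O carbon.

Step 5
Reactants: 7 bicyclic alkene lactone; 8 (triisopropylsiloxy)methyl chloride
Product: 9 (3R,3aS,6aS)-3-[(triisopropylsilyloxy)methyl]-3,3a,4,6a-tetrahydro-2H-cyclopenta[b]furan-2-one
Conditions: LDA, THF, −78 °C; 8, DMPU, −78 to −30 °C
Reagents that add atoms: none
Why: Lactone enolate alkylation with a chloromethyl ether on the convex face of the cis-bicyclo[3.3.0] system installs the masked methylene carbon; the new C3 centre is destroyed in step 19.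

Step 6
Reactants: 9 silyloxymethyl alkene lactone
Product: 10 (2R,3S,4R)-5-oxo-3-(2-oxoethyl)-4-[(triisopropylsilyloxy)methyl]tetrahydrofuran-2-carbaldehyde
Conditions: O3, CH2Cl2, −78 °C; Me2S, −78 °C to rt; used crude
Reagents that add atoms: ozone, [O-][O+]=O
Why: Ozonolysis with reductive work-up cleaves the only C=C bond and unveils the C5 and C8 aldehydes under base-free conditions that leave C3a and C8a untouched.

Step 7
Reactants: 11 pent-1-en-3-one
Product: 12 (Z)-triethyl(penta-1,3-dien-3-yloxy)silane
Conditions: TESOTf, Et3N, Et2O, 0 °C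
Reagents that add atoms: triethylsilyl triflate, CC[Si](CC)(CC)OS(=O)(=O)C(F)(F)F
Why: Soft enolisation and O-silylation of the ethyl ketone should give the favoured Z silyl dienol ether (methyl cis to oxygen, trans to vinyl).

Step 8
Reactants: 12 (Z)-silyl dienol ether; 13 bis(pinacolato)diboron
Product: 14 (±)-(Z)-triethyl{[4,5-bis(4,4,5,5-tetramethyl-1,3,2-dioxaborolan-2-yl)pent-2-en-3-yl]oxy}silane
Conditions: Pt(dba)2 (3 mol %), toluene, 50 °C; filtered and used without chromatography
Reagents that add atoms: none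
Why: Platinum-catalysed alkene diboration; phosphine-free zerovalent platinum adds B–B in the 1,2-mode across the terminal double bond of a 1,3-diene and leaves the trisubstituted enol ether and its geometry intact.

Step 9
Reactants: 10 lactone dialdehyde; 14 racemic vicinal bis(boronate) (2.5 equiv)
Product: 17 5α,8β-dihydroxy-6α-methyl-7α-(triethylsilyloxy)-7β-vinyl-3β-[(triisopropylsilyloxy)methyl]octahydro-2H-cyclohepta[b]furan-2-one, via mono-adduct allylboronate 15 (not isolated), via bis-borate 16 (not isolated)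
Conditions: (R)-TRIP phosphoric acid (10 mol %), 4 Å MS, toluene (0.02 M), −30 °C, then 40 °C; aq. NaHCO3 work-up
Reagents that add atoms: none
Why: Proposed new method: the secondary allylboronate of (R)-14 adds through a phosphoric-acid-activated chair to the unbranched C5 aldehyde (C5–C6 bond), the allyl shift turns the spectator CH2Bpin into a new γ-silyloxy allylboronate (15), and this closes on the C8 aldehyde (C7–C8 bond) to give 16, which is hydrolysed to 17 on work-up. The closest known reaction types are the tandem double allylation of 1,4-dicarbonyl compounds by diene-derived vicinal bis(boronates) to six-membered 1,4-diols, the phosphoric-acid-catalysed kinetic resolution of racemic α-substituted allylboronates, and the ring-closing allylboration of ω-formyl allylboronates; the seven-membered ring, the 2-silyloxy substituent and the fully substituted C7 are new. The cycloheptane closes 7-exo-trig at the C8 carbonyl inside a bicyclic chair. C6 follows from syn-SE2′ delivery on the boron-bearing face of the matched (R)-reagent chosen by the catalyst, and C5 from the E-type crotyl geometry (methyl trans to the boron-bearing carbon, anti adduct, 5α-OH, reset in steps 12 and 13); C7 follows from A(1,3) strain in 15, where the pseudo-axial CH2Bpin of the first chair ends cis to C6, H-6 lies in the alkene plane and the tether reaches only the face anti to the 6-methyl group; C8 follows from the second chair, in which the silyloxy group trans to CH2Bpin gives the trans 7-O/8-O pair with vinyl cis to 8-OH. The step needs the first addition at C5 rather than C8: the C8 aldehyde is α-branched and crowded by the cis C3a side chain, so the hindered secondary boronate held in the catalyst pocket should accept only the CH2CHO terminus, and dilution favours ring closure over a second intermolecular allylation.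

Step 10
Reactants: 17 key-step diol
Product: 18 5α,7α,8β-trihydroxy-6α-methyl-7β-vinyl-3β-[(triisopropylsilyloxy)methyl]octahydro-2H-cyclohepta[b]furan-2-one
Conditions: HF·pyridine, pyridine, THF, 0 °C
Reagents that add atoms: none
Why: Fluoride-mediated desilylation should distinguish the labile triethylsilyl ether from the far more robust primary triisopropylsilyl ether.

Step 11
Reactants: 18 triol; 19 3-methylbutanoic anhydride
Product: 22 5α,7α-dihydroxy-8β-(3-methylbutanoyloxy) lactone, via cyclic 5,7-phenylboronate 20 (not isolated), via acylated phenylboronate 21 (not isolated)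
Conditions: PhB(OH)2, 4 Å MS, toluene, rt; 19, DMAP, Et3N, 40 °C; pinacol, rt
Reagents that add atoms: none
Why: Transient boronate protection; the 5α- and 7α-hydroxyls are 1,3-cis and are tied up as a six-membered phenylboronate, so DMAP-catalysed acylation can take place only at 8-OH before pinacol transesterification releases the diol.

Step 12
Reactants: 22 5α,7α-diol ester
Product: 23 7α-hydroxy-5-oxo-8β-(3-methylbutanoyloxy) lactone
Conditions: Dess–Martin periodinane, NaHCO3, CH2Cl2, 0 °C to rt
Reagents that add atoms: none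
Why: Dess–Martin oxidation acts on the only secondary alcohol under buffered, non-epimerising conditions and leaves the tertiary 7-OH free.

Step 13
Reactants: 23 β-hydroxy ketone
Product: 24 5β,7α-dihydroxy-8β-(3-methylbutanoyloxy) lactone
Conditions: Me4NBH(OAc)3, MeCN/AcOH, −30 °C
Reagents that add atoms: none
Why: Evans–Saksena reduction; the 7α-alkoxyborohydride delivers hydride within a six-membered chair to the α face of C5, giving the 1,3-anti diol and hence the 5β-OH of the target.

Step 14
Reactants: 24 5β,7α-diol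
Product: 25 5β,7α-bis(triethylsilyloxy) lactone
Conditions: TESOTf, 2,6-lutidine, CH2Cl2, −78 to 0 °C
Reagents that add atoms: triethylsilyl triflate, CC[Si](CC)(CC)OS(=O)(=O)C(F)(F)F
Why: Silyl triflate silylation is reactive enough to cap both the secondary and the tertiary alcohol and leaves the ester and lactone untouched.

Step 15
Reactants: 25 bis(silyl ether)
Product: 26 7β-formyl lactone
Conditions: O3, CH2Cl2, −78 °C; PPh3
Reagents that add atoms: ozone, [O-][O+]=O
Why: Ozonolysis of the only alkene converts the vinyl group into the C1′ aldehyde, which has no α-hydrogen and cannot epimerise.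

Step 16
Reactants: 26 aldehyde; 27 (Z)-1-bromoprop-1-ene
Product: 29 7β-[(Z)-1-hydroxybut-2-enyl] lactone (C1′ epimers), via (Z)-prop-1-enyllithium 28 (not isolated)
Conditions: 27, t-BuLi (2 equiv), Et2O, −78 °C; then 26, −90 °C; aq. NH4Cl
Reagents that add atoms: none
Why: Halogen–lithium exchange with retention of alkene geometry, then 1,2-addition, which at low temperature should be much faster at the aldehyde than at the ester or lactone; the uncontrolled C1′ centre is removed in step 17.

Step 17
Reactants: 29 (Z)-allylic alcohol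
Product: 30 7β-[(Z)-but-2-enoyl] bis(triethylsilyl) ether
Conditions: Dess–Martin periodinane, NaHCO3, CH2Cl2, 0 °C
Reagents that add atoms: none
Why: Buffered Dess–Martin oxidation of the only free hydroxyl gives the enone under neutral conditions that should preserve the Z geometry.

Step 18
Reactants: 30 protected enone
Product: 31 3β-hydroxymethyl-5β,7α-dihydroxy enone
Conditions: HF·pyridine, THF, 0 °C to rt
Reagents that add atoms: none
Why: Global fluoride desilylation under mildly acidic conditions removes all three silyl groups without base that could isomerise the enone or shift the ester.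

Step 19
Reactants: 31 triol
Product: 33 target, via primary mesylate 32 (not isolated)
Conditions: MsCl (1.1 equiv), Et3N (5 equiv), CH2Cl2, −20 °C to rt
Reagents that add atoms: none
Why: Selective mesylation of the primary alcohol followed by E1cB elimination of the β-mesyloxy lactone gives the exocyclic methylene group, while the secondary and tertiary alcohols react much more slowly.

**Compound list**
1 | (±)-cyclopent-2-en-1-yl acetate | CC(=O)OC1C=CCC1 | starting material
2 | dimethyl malonate | COC(=O)CC(=O)OC | starting material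
3 | dimethyl 2-[(1R)-cyclopent-2-en-1-yl]malonate | COC(=O)C(C(=O)OC)[C@H]1C=CCC1 | intermediate
4 | 2-[(1R)-cyclopent-2-en-1-yl]malonic acid | OC(=O)C(C(=O)O)[C@H]1C=CCC1 | intermediate
5 | 2-[(1S)-cyclopent-2-en-1-yl]acetic acid | OC(=O)C[C@H]1C=CCC1 | intermediate
6 | (3aS,6R,6aR)-6-iodohexahydro-2H-cyclopenta[b]furan-2-one | C1C(=O)O[C@@H]2[C@H]1CC[C@H]2I | intermediate
7 | (3aS,6aR)-3,3a,4,6a-tetrahydro-2H-cyclopenta[b]furan-2-one | C1C(=O)O[C@@H]2[C@H]1CC=C2 | intermediate
8 | (triisopropylsiloxy)methyl chloride | ClCO[Si](C(C)C)(C(C)C)C(C)C | starting material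
9 | (3R,3aS,6aS)-3-[(triisopropylsilyloxy)methyl] alkene lactone | CC(C)[Si](C(C)C)(C(C)C)OC[C@@H]1C(=O)O[C@@H]2[C@H]1CC=C2 | intermediate
10 | (2R,3S,4R)-lactone dialdehyde | CC(C)[Si](C(C)C)(C(C)C)OC[C@@H]1C(=O)O[C@@H](C=O)[C@H]1CC=O | intermediate
11 | pent-1-en-3-one | C=CC(=O)CC | starting material
12 | (Z)-triethyl(penta-1,3-dien-3-yloxy)silane | C=C/C(O[Si](CC)(CC)CC)=C/C | intermediate
13 | bis(pinacolato)diboron | CC1(C)OB(OC1(C)C)B1OC(C)(C)C(C)(C)O1 | starting material
14 | (±)-(Z)-vicinal bis(boronate), racemic at the CHB carbon | CC1(C)OB(CC(B2OC(C)(C)C(C)(C)O2)/C(O[Si](CC)(CC)CC)=C/C)OC1(C)C | intermediate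
15 | mono-adduct: 5α-borate, C8 aldehyde, allylboronate with CH2Bpin cis to C6 | CC(C)[Si](C(C)C)(C(C)C)OC[C@@H]1C(=O)O[C@@H](C=O)[C@H]1C[C@H](OB2OC(C)(C)C(C)(C)O2)[C@H](C)/C(O[Si](CC)(CC)CC)=C\CB3OC(C)(C)C(C)(C)O3 | intermediate
16 | cyclised 5α,8β-bis(pinacol borate) | CC(C)[Si](C(C)C)(C(C)C)OC[C@@H]1C(=O)O[C@@H]2[C@H]1C[C@H](OB3OC(C)(C)C(C)(C)O3)[C@H](C)[C@@](O[Si](CC)(CC)CC)(C=C)[C@H]2OB4OC(C)(C)C(C)(C)O4 | intermediate
17 | 5α,8β-diol, 7α-OTES, 7β-vinyl, 6α-methyl | CC(C)[Si](C(C)C)(C(C)C)OC[C@@H]1C(=O)O[C@@H]2[C@H]1C[C@H](O)[C@H](C)[C@@](O[Si](CC)(CC)CC)(C=C)[C@H]2O | intermediate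
18 | 5α,7α,8β-triol | CC(C)[Si](C(C)C)(C(C)C)OC[C@@H]1C(=O)O[C@@H]2[C@H]1C[C@H](O)[C@H](C)[C@@](O)(C=C)[C@H]2O | intermediate
19 | 3-methylbutanoic anhydride | CC(C)CC(=O)OC(=O)CC(C)C | starting material
20 | cyclic 5,7-phenylboronate of 18 | CC(C)[Si](C(C)C)(C(C)C)OC[C@@H]1C(=O)O[C@@H]2[C@H]1C[C@@H]3OB(c4ccccc4)O[C@]([C@H]3C)(C=C)[C@H]2O | intermediate
21 | 8β-(3-methylbutanoate) of 20 | CC(C)[Si](C(C)C)(C(C)C)OC[C@@H]1C(=O)O[C@@H]2[C@H]1C[C@@H]3OB(c4ccccc4)O[C@]([C@H]3C)(C=C)[C@H]2OC(=O)CC(C)C | intermediate
22 | 5α,7α-diol 8β-ester | CC(C)[Si](C(C)C)(C(C)C)OC[C@@H]1C(=O)O[C@@H]2[C@H]1C[C@H](O)[C@H](C)[C@@](O)(C=C)[C@H]2OC(=O)CC(C)C | intermediate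
23 | 5-ketone, 7α-OH, 8β-ester | CC(C)[Si](C(C)C)(C(C)C)OC[C@@H]1C(=O)O[C@@H]2[C@H]1CC(=O)[C@H](C)[C@@](O)(C=C)[C@H]2OC(=O)CC(C)C | intermediate
24 | 5β,7α-diol 8β-ester | CC(C)[Si](C(C)C)(C(C)C)OC[C@@H]1C(=O)O[C@@H]2[C@H]1C[C@@H](O)[C@H](C)[C@@](O)(C=C)[C@H]2OC(=O)CC(C)C | intermediate
25 | 5β,7α-bis(triethylsilyl) ether | CC(C)[Si](C(C)C)(C(C)C)OC[C@@H]1C(=O)O[C@@H]2[C@H]1C[C@@H](O[Si](CC)(CC)CC)[C@H](C)[C@@](O[Si](CC)(CC)CC)(C=C)[C@H]2OC(=O)CC(C)C | intermediate
26 | 7β-carbaldehyde | CC(C)[Si](C(C)C)(C(C)C)OC[C@@H]1C(=O)O[C@@H]2[C@H]1C[C@@H](O[Si](CC)(CC)CC)[C@H](C)[C@@](O[Si](CC)(CC)CC)(C=O)[C@H]2OC(=O)CC(C)C | intermediate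
27 | (Z)-1-bromoprop-1-ene | C/C=C\Br | starting material
28 | (Z)-prop-1-enyllithium | C/C=C\[Li] | intermediate
29 | (Z)-allylic alcohol, C1′ epimers | CC(C)[Si](C(C)C)(C(C)C)OC[C@@H]1C(=O)O[C@@H]2[C@H]1C[C@@H](O[Si](CC)(CC)CC)[C@H](C)[C@@](O[Si](CC)(CC)CC)(C(O)/C=C\C)[C@H]2OC(=O)CC(C)C | intermediate
30 | protected (Z)-enone | CC(C)[Si](C(C)C)(C(C)C)OC[C@@H]1C(=O)O[C@@H]2[C@H]1C[C@@H](O[Si](CC)(CC)CC)[C@H](C)[C@@](O[Si](CC)(CC)CC)(C(=O)/C=C\C)[C@H]2OC(=O)CC(C)C | intermediate
31 | 3β-hydroxymethyl triol | OC[C@@H]1C(=O)O[C@@H]2[C@H]1C[C@@H](O)[C@H](C)[C@@](O)(C(=O)/C=C\C)[C@H]2OC(=O)CC(C)C | intermediate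
32 | primary mesylate of 31 | CS(=O)(=O)OC[C@@H]1C(=O)O[C@@H]2[C@H]1C[C@@H](O)[C@H](C)[C@@](O)(C(=O)/C=C\C)[C@H]2OC(=O)CC(C)C | intermediate
33 | (3aS,5R,6S,7S,8S,8aR)-7-[(Z)-but-2-enoyl]-5,7-dihydroxy-6-methyl-3-methylidene-2-oxooctahydro-2H-cyclohepta[b]furan-8-yl 3-methylbutanoate | C=C1C(=O)O[C@@H]2[C@H]1C[C@@H](O)[C@H](C)[C@@](O)(C(=O)/C=C\C)[C@H]2OC(=O)CC(C)C | target

**Step count**
Total step count: 19. Longest linear sequence: 17 (steps 1–6 and 9–19).

**Steps most likely to fail**

Step 9 (key step). The first allylboration may engage the more electrophilic C8 aldehyde, which loses site control. Intermolecular allylation may also outrun the seven-membered ring closure.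
- The fallback separates the two events with known chemistry. It sets out from 9 and comes back at 22.
- Terminus-differentiating ozonolysis of 9 (O3, CH2Cl2/MeOH, NaHCO3; TsOH; NaHCO3, Me2S) places the carbonyl oxide away from the allylic oxygen. It should give the C5 aldehyde C8 dimethyl acetal F1.
- Phosphoric-acid-catalysed allylboration of F1 with 14 gives the homoallylic alcohol allylboronate F2.
- TESOTf and 2,6-lutidine followed by water silylate 5-OH and unmask the acetal under non-acidic conditions, giving the formyl allylboronate F3.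
- F3 undergoes ring-closing allylboration to the 5α,7α-bis(triethylsilyl) ether 8β-alcohol F4.
- Acylation with 19 and DMAP gives the ester F5, and HF·pyridine removes both triethylsilyl groups to give 22.

Step 8. Addition through a π-allyl platinum intermediate may divert the diboration to the 1,4-mode, whose product cannot relay.
- The fallback builds the vicinal bis(boronate) from an alkyne. It sets out from 13 and comes back at 14.
- Commercial pent-1-yn-3-one is O-silylated (TESOTf, Et3N) to the (Z)-silyloxy enyne F6.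
- NHC–copper-catalysed protoboration (CuCl, imidazolinium salt, NaOt-Bu, MeOH, 13) gives first the (E)-dienylboronate F7.
- A second boron–copper addition places copper next to the first boron and, after protonation, gives 14.

Step 16. Attack on, or enolisation of, the lactone and the ester may compete at a very hindered aldehyde, and the propenyl metal may lose part of its geometry.
- The fallback sets out from 26 and comes back at 29.
- Zn(OTf)2/Et3N-mediated addition of propyne is aldehyde-selective and gives the propargylic alcohol F8.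
- Semihydrogenation (H2, Pd/CaCO3–Pb(OAc)2, quinoline) gives the (Z)-allylic alcohol 29.

**Further compounds**
F1 | step 9 | C5 aldehyde C8 dimethyl acetal | CC(C)[Si](C(C)C)(C(C)C)OC[C@@H]1C(=O)O[C@@H](C(OC)OC)[C@H]1CC=O
F2 | step 9 | homoallylic alcohol allylboronate | CC(C)[Si](C(C)C)(C(C)C)OC[C@@H]1C(=O)O[C@@H](C(OC)OC)[C@H]1C[C@H](O)[C@H](C)/C(O[Si](CC)(CC)CC)=C\CB2OC(C)(C)C(C)(C)O2
F3 | step 9 | formyl allylboronate | CC(C)[Si](C(C)C)(C(C)C)OC[C@@H]1C(=O)O[C@@H](C=O)[C@H]1C[C@H](O[Si](CC)(CC)CC)[C@H](C)/C(O[Si](CC)(CC)CC)=C\CB2OC(C)(C)C(C)(C)O2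
F4 | step 9 | 5α,7α-bis(triethylsilyl) ether 8β-alcohol | CC(C)[Si](C(C)C)(C(C)C)OC[C@@H]1C(=O)O[C@@H]2[C@H]1C[C@H](O[Si](CC)(CC)CC)[C@H](C)[C@@](O[Si](CC)(CC)CC)(C=C)[C@H]2O
F5 | step 9 | ester | CC(C)[Si](C(C)C)(C(C)C)OC[C@@H]1C(=O)O[C@@H]2[C@H]1C[C@H](O[Si](CC)(CC)CC)[C@H](C)[C@@](O[Si](CC)(CC)CC)(C=C)[C@H]2OC(=O)CC(C)C
F6 | step 8 | (Z)-silyloxy enyne | C#C/C(O[Si](CC)(CC)CC)=C/C
F7 | step 8 | (E)-dienylboronate | CC1(C)OB(/C=C/C(O[Si](CC)(CC)CC)=C/C)OC1(C)C
F8 | step 16 | propargylic alcohol | CC(C)[Si](C(C)C)(C(C)C)OC[C@@H]1C(=O)O[C@@H]2[C@H]1C[C@@H](O[Si](CC)(CC)CC)[C@H](C)[C@@](O[Si](CC)(CC)CC)(C(O)C#CC)[C@H]2OC(=O)CC(C)C
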